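The plan cuts ring A back to non-aromatic pieces. Its three oxygens (on C5, C7 and C8a) stand meta to one another, and the prenylated C6 sits between the two methoxy carbons. A vinylketene/ynol ether benzannulation writes exactly this pattern. Heating 3-methoxy-2-prenylcyclobut-2-enone with methoxyacetylene makes C8a–C8, C6–C7 and C4a–C8a in one operation and gives 3,5-dimethoxy-4-prenylphenol without any aromatic substitution. The precursor is a four-carbon vinylogous ester that already carries the C5 methoxy and C6 prenyl groups. The phenol is symmetric, with two equivalent free ortho carbons, so a boron-templated condensation with a silyl-protected 2-arylacrolein closes the pyran ring as one regioisomer. Fluoride then frees ring B.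

Key step: step 6

Remark:
- Prenyl = 3-methylbut-2-enyl and TBS = tert-butyldimethylsilyl. Ring atoms carry chromene numbers (O1, C2, C3, C4, C4a, C5–C8, C8a).
- The cyclobutane-1,3-dione is drawn as its dominant enol.
- The sp3 stereocentres of intermediates are racemic, and all vanish before the achiral target.
- Methyl 2-(2,4-dihydroxyphenyl)acetate is assumed to be a catalogue compound.

Step 1
Reactants: 1 5-methylhex-4-enoic acid
Product: 2 5-methylhex-4-enoyl chloride
Conditions: (COCl)2, DMF (cat.), CH2Cl2, 0 °C → rt, concentrate
Reagents that add atoms: oxalyl chloride, O=C(Cl)C(=O)Cl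
Why: Acid chloride formation through the catalytic Vilsmeier-type chloroiminium species runs cold and without strong acid, so the trisubstituted alkene should stay untouched.

Step 2
Reactants: 2 5-methylhex-4-enoyl chloride; 3 ethoxyacetylene
Product: 5 (±)-3-ethoxy-4-(3-methylbut-2-enyl)cyclobut-2-en-1-one, via prenylketene 4 (not isolated)
Conditions: Et3N, excess 3, Et2O/hexanes, slow addition of 2, 0 °C → rt
Reagents that add atoms: none
Why: Dehydrochlorination gives aldoketene 4, which undergoes the ketene–ynol ether [2+2] cycloaddition with the nucleophilic CH terminus of 3 bonding to the ketene carbonyl carbon; slow addition into excess 3 holds back ketene dimerisation, the one-carbon tether rules out an internal ketene–alkene addition, and the C4 stereocentre forms racemic and is erased in step 3.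

Step 3
Reactants: 5 (±)-3-ethoxy-4-(3-methylbut-2-enyl)cyclobut-2-en-1-one
Product: 6 3-hydroxy-2-(3-methylbut-2-enyl)cyclobut-2-en-1-one (enol of 2-prenylcyclobutane-1,3-dione)
Conditions: 1 M aq. HCl, THF, 0 °C → rt
Reagents that add atoms: water, O
Why: Acid-catalysed hydrolysis of a vinylogous ester (addition–elimination of water at C3) frees the 1,3-dione, in which the prenyl-bearing carbon lies between both carbonyls, so it should settle as the more substituted enol 6 with the former stereocentre now sp2, while cold dilute acid is too weak to hydrate the prenyl alkene.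

Step 4
Reactants: 6 3-hydroxy-2-(3-methylbut-2-enyl)cyclobut-2-en-1-one
Product: 7 3-methoxy-2-(3-methylbut-2-enyl)cyclobut-2-en-1-one
Conditions: TMSCHN2, Et2O/MeOH, 0 °C
Reagents that add atoms: trimethylsilyldiazomethane, C[Si](C)(C)C=[N+]=[N-]
Why: O-Methylation of a strongly acidic vinylogous carboxylic acid with a diazoalkane (proton transfer, then SN2 on the methyldiazonium ion) fixes the enol ether on the prenyl-substituted double bond and avoids the C-alkylation and ring cleavage that basic or hot alcoholic conditions could bring.

Step 5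
Reactants: 8 chloroacetaldehyde dimethyl acetal
Product: 11 methoxyacetylene, via 2-chlorovinyl methyl ether 9 (not isolated), via sodium methoxyacetylide 10 (not isolated)
Conditions: NaNH2 (3 equiv), NH3(l), −33 °C; evaporate NH3; cold brine, −70 °C; distil into a cold trap, keep as a cold toluene solution
Reagents that add atoms: none
Why: This is the double base-induced elimination of an α-chloroacetal (loss of MeOH, then of HCl) that serves as the standard alkoxyacetylene synthesis, and the third equivalent of NaNH2 parks the volatile product as acetylide 10 until the aqueous quench.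

Step 6
Reactants: 7 3-methoxy-2-(3-methylbut-2-enyl)cyclobut-2-en-1-one; 11 methoxyacetylene
Product: 16 3,5-dimethoxy-4-(3-methylbut-2-enyl)phenol, via vinylketene 12 (not isolated), via vinylcyclobutenone 13 (not isolated), via dienylketene 14 (not isolated), via cyclohexadienone 15 (not isolated)
Conditions: excess 11, BHT (cat.), toluene, sealed pressure tube, 110 → 150 °C; then KOH, MeOH, rt
Reagents that add atoms: none
Why: Heat opens 7 by conrotatory 4π electrocyclic cleavage of the C(=O)–CH2 bond to vinylketene 12, the ketene C=C of 12 adds 11 in a [2+2] cycloaddition to give 13, 13 reopens to dienylketene 14, and 14 closes and tautomerises through 15 to phenol 16. This is the Danheiser benzannulation of a cyclobutenone with an alkynyl ether; the alkoxy donor on C3 of 7 lies at the edge of the usual scope, yet the adduct 13 formed in every such reaction is itself a 3-alkoxycyclobutenone that opens thermally, so only a higher temperature is expected for 7, whose CH2 terminus lacks accelerating substituents. Ring A closes by disrotatory 6π electrocyclisation of 14, which makes C4a–C8a after the cycloaddition has laid down C8a–C8 and C6–C7. No stereocentre is created in 16, since the racemic quaternary carbon of 13 ends as aromatic C6. The regiochemistry required is union of the unsubstituted alkyne carbon with the ketene carbonyl carbon, and the polarisation of the ynol ether (nucleophilic at the carbon remote from oxygen) against the electrophilic ketene centre secures it, placing the incoming methoxy group beside the prenyl carbon. Chemoselectivity for arene formation over capture of the ketenes by the prenyl alkene or by 16 rests on the reversible opening of 13 that feeds the fast 6π closure, on excess 11, on the methyl ynol ether being unable to fragment by retro-ene loss of an alkene, and on the final KOH/MeOH treatment that returns any aryl ester to 16.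

Step 7
Reactants: 17 methyl 2-(2,4-dihydroxyphenyl)acetate
Product: 18 methyl 2-[2,4-bis(tert-butyldimethylsilyloxy)phenyl]acetate
Conditions: TBSCl, imidazole, DMF, rt
Reagents that add atoms: tert-butyldimethylsilyl chloride, CC(C)(C)[Si](C)(C)Cl
Why: Imidazole-promoted silylation of phenols is routine, and aryl TBS ethers should survive hydride, amine base and hot acetic acid yet leave with fluoride under near-neutral conditions.

Step 8
Reactants: 18 methyl 2-[2,4-bis(tert-butyldimethylsilyloxy)phenyl]acetate
Product: 20 2-[2,4-bis(tert-butyldimethylsilyloxy)phenyl]acetaldehyde, via aluminium hemiacetal 19 (not isolated)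
Conditions: i-Bu2AlH, CH2Cl2, −78 °C; aq. potassium sodium tartrate
Reagents that add atoms: none
Why: Partial ester reduction with i-Bu2AlH stops at the aldehyde level because the tetrahedral aluminium hemiacetal 19 persists at −78 °C until the quench.

Step 9
Reactants: 20 2-[2,4-bis(tert-butyldimethylsilyloxy)phenyl]acetaldehyde
Product: 22 2-[2,4-bis(tert-butyldimethylsilyloxy)phenyl]prop-2-enal, via Mannich base 21 (not isolated)
Conditions: [Me2N=CH2]I, Et3N, CH2Cl2, rt; use at once, BHT
Reagents that add atoms: N,N-dimethylmethyleneiminium iodide (Eschenmoser's salt), C[N+](C)=C.[I-]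
Why: In this Mannich α-methylenation of an aldehyde, the readily formed enol of the arylacetaldehyde adds to the iminium salt and the racemic Mannich base 21 loses Me2NH by E1cB elimination under anhydrous conditions that spare the silyl ethers.

Step 10
Reactants: 16 3,5-dimethoxy-4-(3-methylbut-2-enyl)phenol; 22 2-[2,4-bis(tert-butyldimethylsilyloxy)phenyl]prop-2-enal
Product: 25 3-[2,4-bis(tert-butyldimethylsilyloxy)phenyl]-5,7-dimethoxy-6-(3-methylbut-2-enyl)-2H-chromene, via dioxaborin 23 (not isolated), via o-quinone methide 24 (not isolated)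
Conditions: PhB(OH)2, AcOH, toluene, Dean–Stark reflux, slow addition of 22
Reagents that add atoms: none
Why: In this boronic-acid-templated chromene annulation of a phenol with an α,β-unsaturated aldehyde, the three components condense to racemic dioxaborin 23 so that C4a bonds to the aldehyde carbon only, thermal loss of PhBO gives o-quinone methide 24, and oxa-6π electrocyclisation forms O1–C2; the two ortho carbons of 16 are equivalent and the para carbon is blocked, so one regioisomer should result.

Step 11
Reactants: 25 3-[2,4-bis(tert-butyldimethylsilyloxy)phenyl]-5,7-dimethoxy-6-(3-methylbut-2-enyl)-2H-chromene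
Product: 26 dehydroglyasperin D
Conditions: TBAF, AcOH, THF, 0 °C, Ar
Reagents that add atoms: none
Why: Fluoride-induced cleavage of aryl silyl ethers is fast at 0 °C, and the AcOH buffer under argon keeps the resorcinol protonated, which should protect the oxidation-prone 2'-hydroxyisoflav-3-ene and leave the prenyl group and the chromene intact.

Compound list
1 | 5-methylhex-4-enoic acid | CC(C)=CCCC(=O)O | starting material
2 | 5-methylhex-4-enoyl chloride | CC(C)=CCCC(=O)Cl | intermediate
3 | ethoxyacetylene | CCOC#C | starting material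
4 | prenylketene, 5-methylhexa-1,4-dien-1-one (not isolated) | CC(C)=CCC=C=O | intermediate
5 | (±)-3-ethoxy-4-(3-methylbut-2-enyl)cyclobut-2-en-1-one | CCOC1=CC(=O)C1CC=C(C)C | intermediate
6 | 3-hydroxy-2-(3-methylbut-2-enyl)cyclobut-2-en-1-one (enol of 2-prenylcyclobutane-1,3-dione) | OC1=C(CC=C(C)C)C(=O)C1 | intermediate
7 | 3-methoxy-2-(3-methylbut-2-enyl)cyclobut-2-en-1-one | COC1=C(CC=C(C)C)C(=O)C1 | intermediate
8 | chloroacetaldehyde dimethyl acetal | COC(CCl)OC | starting material
9 | 2-chlorovinyl methyl ether, E/Z mixture (not isolated) | COC=CCl | intermediate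
10 | sodium methoxyacetylide (not isolated) | [Na+].[C-]#COC | intermediate
11 | methoxyacetylene | COC#C | intermediate
12 | vinylketene, 2-(1-methoxyethenyl)-5-methylhexa-1,4-dien-1-one (not isolated) | COC(=C)C(CC=C(C)C)=C=O | intermediate
13 | (±)-3-methoxy-4-(1-methoxyethenyl)-4-(3-methylbut-2-enyl)cyclobut-2-en-1-one (not isolated) | COC1=CC(=O)C1(CC=C(C)C)C(=C)OC | intermediate
14 | dienylketene, 3,5-dimethoxy-4-(3-methylbut-2-enyl)hexa-1,3,5-trien-1-one, isomer with ketene arm cis to the methoxyvinyl group (not isolated) | O=C=C/C(OC)=C(CC=C(C)C)\C(=C)OC | intermediate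
15 | 3,5-dimethoxy-4-(3-methylbut-2-enyl)cyclohexa-2,4-dien-1-one (not isolated) | COC1=CC(=O)CC(OC)=C1CC=C(C)C | intermediate
16 | 3,5-dimethoxy-4-(3-methylbut-2-enyl)phenol | COc1cc(O)cc(OC)c1CC=C(C)C | intermediate
17 | methyl 2-(2,4-dihydroxyphenyl)acetate | COC(=O)Cc1ccc(O)cc1O | starting material
18 | methyl 2-[2,4-bis(tert-butyldimethylsilyloxy)phenyl]acetate | COC(=O)Cc1ccc(O[Si](C)(C)C(C)(C)C)cc1O[Si](C)(C)C(C)(C)C | intermediate
19 | diisobutylaluminium alkoxide of the methyl hemiacetal of 20, racemic (not isolated) | COC(Cc1ccc(O[Si](C)(C)C(C)(C)C)cc1O[Si](C)(C)C(C)(C)C)O[Al](CC(C)C)CC(C)C | intermediate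
20 | 2-[2,4-bis(tert-butyldimethylsilyloxy)phenyl]acetaldehyde | O=CCc1ccc(O[Si](C)(C)C(C)(C)C)cc1O[Si](C)(C)C(C)(C)C | intermediate
21 | (±)-2-[2,4-bis(tert-butyldimethylsilyloxy)phenyl]-3-(dimethylamino)propanal (not isolated) | CN(C)CC(C=O)c1ccc(O[Si](C)(C)C(C)(C)C)cc1O[Si](C)(C)C(C)(C)C | intermediate
22 | 2-[2,4-bis(tert-butyldimethylsilyloxy)phenyl]prop-2-enal | C=C(C=O)c1ccc(O[Si](C)(C)C(C)(C)C)cc1O[Si](C)(C)C(C)(C)C | intermediate
23 | (±)-4-{1-[2,4-bis(tert-butyldimethylsilyloxy)phenyl]ethenyl}-5,7-dimethoxy-6-(3-methylbut-2-enyl)-2-phenyl-4H-1,3,2-benzodioxaborinine (not isolated) | COc1cc2OB(c3ccccc3)OC(C(=C)c3ccc(O[Si](C)(C)C(C)(C)C)cc3O[Si](C)(C)C(C)(C)C)c2c(OC)c1CC=C(C)C | intermediate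
24 | o-quinone methide, (6Z)-6-{2-[2,4-bis(tert-butyldimethylsilyloxy)phenyl]prop-2-enylidene}-3,5-dimethoxy-4-(3-methylbut-2-enyl)cyclohexa-2,4-dien-1-one (not isolated) | COC1=CC(=O)/C(=C\C(=C)c2ccc(O[Si](C)(C)C(C)(C)C)cc2O[Si](C)(C)C(C)(C)C)C(OC)=C1CC=C(C)C | intermediate
25 | 3-[2,4-bis(tert-butyldimethylsilyloxy)phenyl]-5,7-dimethoxy-6-(3-methylbut-2-enyl)-2H-chromene | COc1cc2c(c(OC)c1CC=C(C)C)C=C(c1ccc(O[Si](C)(C)C(C)(C)C)cc1O[Si](C)(C)C(C)(C)C)CO2 | intermediate
26 | dehydroglyasperin D, 4-[5,7-dimethoxy-6-(3-methylbut-2-enyl)-2H-chromen-3-yl]benzene-1,3-diol | COc1cc2c(c(OC)c1CC=C(C)C)C=C(c1ccc(O)cc1O)CO2 | target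

Total step count: 11
Longest linear sequence: 7 steps (1, 2, 3, 4, 6, 10, 11)

Steps most likely to fail

Step 6. The donor-stabilised four-membered ring may open only at temperatures at which the volatile ynol ether polymerises, and the phenol may be acylated by the ketene while both are present. The fallback reaches the same ketene photochemically at room temperature by a Wolff rearrangement, the diazo ketone variant of the benzannulation. It sets out from 2. MeNH(OMe)·HCl and Et3N in CH2Cl2 should give N-methoxy-N,5-dimethylhex-4-enamide F1. 1-Methoxyvinyllithium (methyl vinyl ether, t-BuLi, THF) should turn this into 2-methoxy-7-methylocta-1,6-dien-3-one F2. LiN(SiMe3)2 and CF3CO2CH2CF3 at −78 °C should acylate the only enolisable carbon to give 1,1,1-trifluoro-5-methoxy-3-(3-methylbut-2-enyl)hex-5-ene-2,4-dione F3. MsN3, Et3N and H2O in MeCN should then effect detrifluoroacetylative diazo transfer to 4-diazo-2-methoxy-7-methylocta-1,6-dien-3-one F4. Irradiation of F4 with excess 11 expels N2 with migration of the methoxyvinyl group. The fallback comes back to the route at 12, which is trapped to 13 without heating, and a separate gentle heating carries 13 on to 16 when no free ketene 12 is left.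

Step 10. Conjugate attack of the electron-rich arene on the unsubstituted β-carbon of the enal, or self-addition and polymerisation of the enal, may outrun the templated 1,2-addition. The fallback makes the C3=C4 bond by ring-closing metathesis. It sets out from 16 and 22. MgCl2, Et3N and paraformaldehyde in MeCN at reflux (ortho-specific magnesium phenoxide formylation) should convert 16 into 6-hydroxy-2,4-dimethoxy-3-(3-methylbut-2-enyl)benzaldehyde F5. Luche reduction of 22 (NaBH4, CeCl3·7H2O, MeOH, 0 °C) should give 2-[2,4-bis(tert-butyldimethylsilyloxy)phenyl]prop-2-en-1-ol F6. Mitsunobu etherification (PPh3, DIAD, THF) should join the two as 6-{2-[2,4-bis(tert-butyldimethylsilyloxy)phenyl]prop-2-enyloxy}-2,4-dimethoxy-3-(3-methylbut-2-enyl)benzaldehyde F7. Wittig methylenation (Ph3P=CH2, THF) should give 1-{2-[2,4-bis(tert-butyldimethylsilyloxy)phenyl]prop-2-enyloxy}-2-ethenyl-3,5-dimethoxy-4-(3-methylbut-2-enyl)benzene F8. The second-generation Grubbs catalyst in CH2Cl2 at reflux should close the six-membered ring with loss of ethene, because the trisubstituted prenyl alkene engages far more slowly. The fallback comes back to the route at 25.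

Step 2. Dimerisation and amine-induced oligomerisation of the monoalkylketene may outrun the cycloaddition. The fallback puts the prenyl group on the alkyne and lets a more reactive ketene perform the [2+2] addition, which also sets the correct enol ether directly. It sets out from 10, made from 8 as in step 5. Prenyl bromide in NH3(l) should give 1-methoxy-5-methylhex-4-en-1-yne F9. Dichloroketene (Cl3CCOCl, Zn(Cu), Et2O) should add to the ynol ether, which is far more nucleophilic than the alkene, to give 4,4-dichloro-3-methoxy-2-(3-methylbut-2-enyl)cyclobut-2-en-1-one F10. Reductive dechlorination (Zn, AcOH, TMEDA, EtOH, 0 °C) comes back to the route at 7 and replaces steps 1 to 4.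

Further compounds
F1 | step 6 | N-methoxy-N,5-dimethylhex-4-enamide | CC(C)=CCCC(=O)N(C)OC
F2 | step 6 | 2-methoxy-7-methylocta-1,6-dien-3-one | C=C(OC)C(=O)CCC=C(C)C
F3 | step 6 | (±)-1,1,1-trifluoro-5-methoxy-3-(3-methylbut-2-enyl)hex-5-ene-2,4-dione | C=C(OC)C(=O)C(CC=C(C)C)C(=O)C(F)(F)F
F4 | step 6 | 4-diazo-2-methoxy-7-methylocta-1,6-dien-3-one | C=C(OC)C(=O)C(=[N+]=[N-])CC=C(C)C
F5 | step 10 | 6-hydroxy-2,4-dimethoxy-3-(3-methylbut-2-enyl)benzaldehyde | COc1cc(O)c(C=O)c(OC)c1CC=C(C)C
F6 | step 10 | 2-[2,4-bis(tert-butyldimethylsilyloxy)phenyl]prop-2-en-1-ol | C=C(CO)c1ccc(O[Si](C)(C)C(C)(C)C)cc1O[Si](C)(C)C(C)(C)C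
F7 | step 10 | 6-{2-[2,4-bis(tert-butyldimethylsilyloxy)phenyl]prop-2-enyloxy}-2,4-dimethoxy-3-(3-methylbut-2-enyl)benzaldehyde | COc1cc(OCC(=C)c2ccc(O[Si](C)(C)C(C)(C)C)cc2O[Si](C)(C)C(C)(C)C)c(C=O)c(OC)c1CC=C(C)C
F8 | step 10 | 1-{2-[2,4-bis(tert-butyldimethylsilyloxy)phenyl]prop-2-enyloxy}-2-ethenyl-3,5-dimethoxy-4-(3-methylbut-2-enyl)benzene | COc1cc(OCC(=C)c2ccc(O[Si](C)(C)C(C)(C)C)cc2O[Si](C)(C)C(C)(C)C)c(C=C)c(OC)c1CC=C(C)C
F9 | step 2 | 1-methoxy-5-methylhex-4-en-1-yne | COC#CCC=C(C)C
F10 | step 2 | 4,4-dichloro-3-methoxy-2-(3-methylbut-2-enyl)cyclobut-2-en-1-one | COC1=C(CC=C(C)C)C(=O)C1(Cl)Cl
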